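The numbers in the tables come from a simulation for substances that don't exist, noise included.

The vessel is closed and stirred and starts with no gas in solution, so in the first readings you are watching dissolved gas fill in as well as the free catalyst at work.

all flasks: gas phase 21 mM (held)

|  | starting material | free catalyst | remark | time |
|---|---|---|---|---|
| gamma | 0.13 M | 0.35 mol% | run made earlier |  |
| zeta | 0.13 M | 1.4 mol% | run made earlier |  |
| theta | 0.26 M | 0.7 mol% | run made earlier |  |
| flask | 0.13 M | 0.7 mol% |  | 3.0 h |

| run | time / h | target / % |
|---|---|---|
| gamma | 0.200 | 1.6 |
| gamma | 0.333 | 3.0 |
| gamma | 0.417 | 4.3 |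
| gamma | 0.667 | 8.0 |
| gamma | 1.00 | 10.1 |
| gamma | 1.50 | 13.1 |
| gamma | 2.50 | 16.0 |
| zeta | 0.200 | 6.0 |
| zeta | 0.333 | 12.9 |
| zeta | 0.417 | 16.8 |
| zeta | 0.667 | 24.3 |
| zeta | 1.00 | 32.1 |
| zeta | 1.50 | 41.4 |
| zeta | 2.50 | 46.5 |
| theta | 0.200 | 6.4 |
| theta | 0.667 | 19.5 |
| theta | 1.00 | 26.4 |
| theta | 1.50 | 34.2 |
| theta | 2.50 | 40.3 |

(readings scatter by 1 percentage point)

- target at 3.0 h, in percent of the starting material charged
- concentration of dissolved gas in solution at 50 min, in percent of saturation
- the change that raises the amount of target at 3.0 h, in percent of the starting material charged most ("none" if none brings more than 2 percentage points) (Monday's / Saturday's / Friday's / none)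
- amount of target at 3.0 h, in percent of the starting material charged, after Friday's

- at the start none of the gas phase is in solution

- Monday's: doubling the amount of free catalyst, all else as stated
- Saturday's: doubling the transfer coefficient of the gas phase, all else as stated
- Friday's: doubling the saturation concentration of gas phase, all else as stated

Work in powers of ten. For each run take D, the base-ten logarithm of [starting material] charged over [starting material] left, which rises evenly in a pseudo-first-order run with steady catalyst and steady [dissolved gas]. At the last readings:

gamma: D = 0.0757
zeta: D = 0.272
theta: D = 0.224

If D follows the catalyst charge, gamma and zeta scale to this flask's loading, and their mean is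

D = 0.144 at 2.50 h.

But D slows. In zeta it gains 0.168 in the first hour, then 0.0395 over the last interval. Scaling that late gain to the remaining 0.500 h gives

D = 0.154, target 29.9%.

That is my reckoning, and the number to carry is this D, the decades of starting material the flask's catalyst charge gets through by 3.0 h.

Is one number enough? No. Four times gamma's loading gives zeta only 3.59 times its D. Theta holds zeta's catalyst concentration yet ends 6.2 percentage points lower, against a scatter of 1 point. And these runs share one saturation, 21 mM, so they cannot show how D moves with it.

The forecast gives 29% (26.5% to 31.5%), 90% of saturation, Monday's as best and 37% after Friday's, holding that “the gas dependence looks saturating”.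

The flask gives 30.9%, which is D = 0.161, with dissolved gas at 85.7% of saturation at 50 min.

    free catalyst → spent catalyst (k = 0.0170 /min)
    starting material + dissolved gas + free catalyst → free catalyst + target (k = 450 /M²/min)
    gas phase ⇌ dissolved gas, rate k3*(csat - [dissolved gas]) (kL = 0.130 /min)

By 3.0 h free catalyst stands at 4.69% of its charge. The rate is first order in [dissolved gas]; taking twice the carried D gives target 50.8%. Friday's reaches 52.7%, a gain of 22 points against 18 points for Monday's.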